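(Readings and results stem from a simulated flask for substances that don't exist, noise included.)

The vessel is closed, stirred and isothermal. Free monomer enters chains through initiator, and protic impurity is charged with it.

the same everywhere: initiator 0.21 mM

|  | free monomer | protic impurity | temperature | remark | time |
|---|---|---|---|---|---|
| grey | 0.025 M | 2.5 mM | 79 °C | run made earlier |  |
| green | 0.038 M | 2.5 mM | 120 °C | run made earlier |  |
| noon | 0.050 M | 2.50 mM | 110 °C |  | 12 min |
| summer | 0.050 M | 2.50 mM | 60 °C |  | 12 min |
| dawn | 0.050 M | 2.50 mM | 85 °C |  | 12 min |
| midnight | 0.050 M | 2.50 mM | 135 °C |  | 12 min |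

| run | time / min | monomer in chains / % |
|---|---|---|
| grey | 5.00 | 91.0 |
| grey | 10.0 | 90.7 |
| grey | 15.0 | 90.1 |
| grey | 25.0 | 90.7 |
| grey | 40.0 | 90.7 |
| grey | 80.0 | 91.1 |
| green | 0.667 | 93.8 |
| green | 2.00 | 93.8 |
| green | 3.00 | 93.3 |
| green | 5.00 | 93.5 |
| green | 8.00 | 93.3 |
| green | 10.0 | 93.5 |

(standard deviation of a reading: 0.3 percentage points)

1. which flask leads in amount of monomer in chains, in percent of the free monomer charged ("all alike" within 1.5 percentage points) (noon / summer / dawn / midnight / all alike)
2. how much monomer in chains is there at the end, in percent of the free monomer charged: noon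
3. how much monomer in chains is there at the end, in percent of the free monomer charged: summer
4. how much monomer in chains is there at the end, in percent of the free monomer charged: dawn
5. how much monomer in chains is there at the end, in percent of the free monomer charged: midnight



1. Both earlier runs read flat in time, grey from 5.00 min and green from 0.667 min. Grey reads 90.7 % at 40.0 min, and green reads 93.5 % at 10.0 min.

2. The new flasks have one common ratio, [protic impurity]/[free monomer] = 0.0500. This is the impurity share, in the usual term the equivalents of protic impurity per free monomer charged. In words, if each protic impurity removes one free monomer, the share is the part of the charge that stays out of chains.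

3. Grey has a share of 0.100, which reckons to 90.0 %. Green has 0.0658, which reckons to 93.4 %. Green's reading lies 0.079 percentage points above its reckoning. Grey's reading lies 0.7 points above its reckoning, more than the scatter of 0.3 points. That gap in grey is less than the margin of 1.5 points.

4. Is one number enough? The share holds no time and no temperature. Summer at 60 °C is colder than grey, and midnight at 135 °C is hotter than green, so these two flasks lie outside the temperature span of the runs. Even so, the reckoning here commits to 95.0 % in each flask.

5. The forecast says all alike: noon 95.1 % (94.5 % to 95.6 %), summer 95 % (91.5 % to 95.7 %), dawn 95.2 % (94.6 % to 95.7 %), midnight 95 % (93.8 % to 95.6 %). It reads the runs as “a nearly temperature-independent stoichiometric loss of about 2.4 mM of monomer to the impurity”. Its dawn value stands 0.2 points above the reckoning here.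

6. The flasks give all alike: noon 95.0 %, summer 95.1 %, dawn 95.0 %, midnight 95.0 %.

    free monomer + initiator → living end + monomer in chains (k = 4.60 L mol⁻¹ s⁻¹, Ea = 38.0 kJ mol⁻¹)
    free monomer + living end → monomer in chains + living end, rate k2*[living end]*[free monomer] (k = 200 L mol⁻¹ s⁻¹, Ea = 51.0 kJ mol⁻¹)
    protic impurity + free monomer → quenched substrate (k = 2.70 L mol⁻¹ s⁻¹, Ea = 59.0 kJ mol⁻¹)
    (constants at 60 °C)

The share's 95.0 % stands within 0.13 points of summer's 95.1 %. Summer, the coldest flask, already holds 95.1 % in chains at 6.00 min, with free monomer at 0 %. A neighbour of summer is charged with 0.010 M of protic impurity. Its share is 0.200, which reckons to 80.0 % in chains. That neighbour gives 80.8 %, with quenched substrate at 19.2 % of the free monomer charged and 4.2 % of its protic impurity left.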